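A constant in reciprocal minutes divided by one in litres per mole per minute is a concentration, and in this flask that quotient is what I look for.

free monomer 43 mM; initiator 0.86 mM; impurity 0.25 mM; time 10 d

    free monomer + living end → monomer in chains + living end, rate k1*[living end]*[free monomer] (k1 = 2.75 L mol⁻¹ min⁻¹)
    free monomer → decomposition product (k2 = 2.95 × 10⁻⁶ min⁻¹)
    initiator → spent initiator B (k3 = 0.00104 min⁻¹)
    monomer in chains + living end → free monomer + living end, rate k4*[living end] as long as [monomer in chains] is above zero (k4 = 0.0152 min⁻¹)
    free monomer + initiator → living end + monomer in chains (k5 = 0.173 L mol⁻¹ min⁻¹)
    initiator + impurity → spent initiator A (k6 = 3040 L mol⁻¹ min⁻¹)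

- the average divides the monomer in chains by the number of chains begun, living and dead together
- run time (flask): 10 d

- whether the average number of monomer units in a chain (chains begun, living or dead) reaches 40 by 10 d (yes / no)
- average number of monomer units in a chain (chains begun, living or dead) at 10 d

Growth and its reverse both carry [living end] to the first power, so the net uptake of free monomer into growing chains is [living end] times the difference between 2.75 L mol⁻¹ min⁻¹·[free monomer] and 0.0152 min⁻¹. Uptake therefore stops, at any [living end] above zero and while monomer in chains is present, at the ceiling concentration (the equilibrium monomer concentration), the reverse constant over the growth constant, 5.53 mM.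

For the number of chains begun I set up a table of three rows for the initiator, each a pseudo-first-order constant at the charge: with impurity 0.760 min⁻¹, with free monomer 0.00744 min⁻¹, alone 0.00104 min⁻¹. The first row stands far above the second, so I let the impurity take its 0.25 mM of initiator first, which leaves 0.610 mM. The second row is larger than the third, and their split, reckoned at the charge, gives 87.7 % of that remainder to chains, so I estimate 0.535 mM chains begun.

With that [living end], free monomer relaxes with a pseudo-first-order constant of 0.00147 min⁻¹, and 10 d holds 21.2 such lifetimes, so I put free monomer at the ceiling by then. I leave out the decomposition product, since at the ceiling its step takes 0.235 mM over 10 d, far less than the 37.5 mM that goes into chains. Monomer in chains is then 37.5 mM, and I commit to an average of 70.0, which is more than 40, so my answer is yes.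

The forecast says yes and 71, within 66 to 76, with the words “Free monomer then relaxes within a few thousand minutes to the ceiling”.

The simulation gives yes, with the length reached at 0.469 d, and 70.3 at 10 d.

In this flask at 3.45 d, monomer in chains is made 1.00 times as fast as it is used up, each step taken net, and at 10.0 d free monomer stands at 12.8 % of its charge, against 12.9 % for the ceiling. In the flask with half the free monomer and all other amounts as they are, I keep the ceiling of 5.53 mM and redo the split of the second and third rows, which gives 33.5, and that run ends at 33.9.

All constants come from no measurement, and the outcome is calculated.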